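Sunday's run could not go on as it began. Its first reading had lost 8.20% of the electrophile in 4.00 min, and that slope, kept for 4.0 h, removes 492% of the charge. The rate had to fall, so I looked for the law of its fall.

| setting | Sunday's | flask |
|---|---|---|
| electrophile | 33 mM | 33 mM |
| nucleophile | 3 equiv | 3.00 equiv |
| remark | the very flask that is asked about, followed so far |  |
| time |  | 4.0 h |

Sunday's run (percent of the electrophile charged)

| time / min | electrophile / % | target / % |
|---|---|---|
| 4.00 | 91.8 | 7.6 |
| 6.00 | 88.7 | 12.4 |
| 8.00 | 84.9 | 15.3 |
| 15.0 | 73.6 | 25.9 |
| 20.0 | 68.4 | 31.9 |
| 30.0 | 57.3 | 43.4 |
| 50.0 | 42.5 | 57.4 |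

(scatter of a reading: 0.5 percentage points)

- what was read earlier has a scatter of 0.5 percentage points, one standard deviation
- the earlier runs do not show how much of nucleophile is bound; that part of a forecast is a guess

- part of the electrophile that has reacted at 4.0 h
- share of the unused nucleophile that is free and not bound as protonated nucleophile, at 4.0 h

I counted nucleophile lost per conversion. With one, the second-order pace read 0.00715 min⁻¹ at 15.0 min and 0.00643 min⁻¹ at 50.0 min, so it drifted. With two, one reacting and one bound as protonated nucleophile, it read 0.00753 min⁻¹ and 0.00744 min⁻¹. I kept two. The 3.00 equiv charged exceed the 2 equiv that full conversion then takes, so electrophile is the limiting reagent.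

The logarithm of free nucleophile over electrophile, each as a fraction of its charge, then rises straight with time. My clock number is rate constant times charged electrophile times time, the height that line reaches at these equivalents: 1.79. It gave 93.7% reacted and 54.6% free. The same number gave both answers, and both rested on my count of 2, which stayed a guess: the earlier runs do not show how much nucleophile is bound.

The forecast said 94% and 57%, above my figures: “The run therefore favours nearly full binding, though this is not proven.”

The flask gave 93.5% reacted and 54.8% free.

    electrophile + nucleophile → acid set free + target (k = 0.00370 L mol⁻¹ s⁻¹)
    nucleophile + acid set free ⇌ protonated nucleophile, settled at all times (K = 54000 L mol⁻¹)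
    acid set free + target → side product (k = 0.0150 L mol⁻¹ s⁻¹)
    target → over-reaction product (k = 6.00 × 10⁻⁷ s⁻¹)

In the flask, electrophile fell from 63.4% at 0.400 h to 6.48% at 4.00 h, while protonated nucleophile rose to 30.8 mM and acid set free, far less than that, stood at 0.0153 mM. Side product had reached 0.172% and over-reaction product 0.621%, with no visible effect on conversion. My reckoning lay 0.2 percentage points above the flask. The neighbour flask, same equivalents at 82 mM electrophile, has clock number 4.44, which gives 99.6%. That flask reached 99.6%.

All runs were computed for substances that don't exist, and the scatter is random.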